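**Retrosynthetic overview**
1. Endgame: the PMB, TBDPS and TMSE groups come off last. The C10 ester is cut (Yamaguchi) into a tricyclic (10S)-allylic alcohol and a (9Z)-C16 acid made by a Z-selective Wittig reaction.
2. Ring A decoration: the C10 alcohol comes from Luche reduction of an enone, the enone from allylic C–H oxidation of the C8 enoate, and the enoate from Pd carbonylation of the enol triflate of a tricyclic C8 ketone.
3. Ring C (formed last): the C6–C7 bond is made by a new cobalt-hydride MHAT/radical–polar crossover hydroalkylation of the isopropenyl group with a regiodefined enol silane.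
4. Ring A (formed second): enamine Michael/aldol spiroannulation of a 2,5-cis cyclopentanecarbaldehyde with methyl vinyl ketone sets C1.
5. Ring B (formed first): ring contraction of (+)-limonene oxide (C5 from the chiral pool) by oxygenation of the ring methyl, glycol cleavage and aldol condensation. C2 is set by face-selective conjugate reduction.

Assumption: commercial (+)-limonene oxide is the cis/trans mixture with fixed 4R configuration; the undefined epoxide/carbinol centres of 1–5 and 7 are erased in steps 5 and 6 and are left open in the SMILES.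

Numbering (cedrane):
- C1 quaternary, C2 CH(C12), C3, C4, C5 CH, C6 CMe2, C7 bridgehead CH, C8 (bears C15), C9, C10, C11 CH2 bridge.
- Ring A = C1, C10, C9, C8, C7, C11. Ring B = C1–C5. Ring C = C1, C5, C6, C7, C11.
- Target = (1S,2S,5S,7R,10S). C12, C6 and C11 lie on the same face of ring B.
- TBDPS = tert-butyldiphenylsilyl, TES = triethylsilyl, TMSE = 2-(trimethylsilyl)ethyl, PMB = 4-methoxybenzyl.

Step 1
Reactants: 1 (+)-limonene oxide [(4R)-1,2-epoxy-p-menth-8-ene; cis/trans mixture]
Product: 2 (4R)-p-mentha-1(7),8-dien-2-ol (carbinol epimers)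
Conditions: LDA (2.5 equiv), Et2O, 0 °C to reflux; aq NH4Cl
Reagents that add atoms: none
Why: Lithium amide epoxide-to-allylic-alcohol isomerisation (syn β-elimination) takes a proton from the least hindered methyl group, which gives the exocyclic methylene next to the carbinol and leaves C4 and the isopropenyl group untouched.

Step 2
Reactants: 2 (4R)-p-mentha-1(7),8-dien-2-ol
Product: 3 (6R)-6-isopropenyl-1-oxaspiro[2.5]octan-4-ol (epimer mixture)
Conditions: VO(acac)2 (2 mol %), t-BuOOH (1.2 equiv, decane), CH2Cl2, 0 °C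
Reagents that add atoms: tert-butyl hydroperoxide, CC(C)(C)OO
Why: Hydroxyl-directed vanadium-catalysed epoxidation oxidises only the allylic-alcohol alkene and spares the isopropenyl group, and the new centre is erased in step 5.

Step 3
Reactants: 3 (6R)-6-isopropenyl-1-oxaspiro[2.5]octan-4-ol
Product: 4 (4R)-1-(hydroxymethyl)-4-isopropenylcyclohexane-1,2-diol (epimer mixture)
Conditions: NaOH (0.5 M aq), t-BuOH, 70 °C
Reagents that add atoms: water, O
Why: Base-mediated epoxide opening (with Payne equilibration, all pathways converge on the same 1,2,7-triol constitution) places oxygen on the former ring methyl carbon, and the alkene is inert to hydroxide.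

Step 4
Reactants: 4 (4R)-1-(hydroxymethyl)-4-isopropenylcyclohexane-1,2-diol
Product: 5 (4R)-1-[(TBDPS-oxy)methyl]-4-isopropenylcyclohexane-1,2-diol
Conditions: TBDPSCl (1.05 equiv), imidazole (2.2 equiv), CH2Cl2/DMF, 0 °C
Reagents that add atoms: tert-butyl(chloro)diphenylsilane, CC(C)(C)[Si](Cl)(c1ccccc1)c1ccccc1
Why: Sterically controlled silyl ether formation, since the bulky chlorosilane reacts only with the primary hydroxyl and leaves the secondary/tertiary glycol free for cleavage.

Step 5
Reactants: 5 (4R)-1-[(TBDPS-oxy)methyl]-4-isopropenylcyclohexane-1,2-diol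
Product: 6 (3R)-7-(TBDPS-oxy)-3-isopropenyl-6-oxoheptanal
Conditions: NaIO4 (1.5 equiv), THF/H2O (3:1), 0 °C to rt
Reagents that add atoms: none
Why: Malaprade glycol cleavage opens the ring at neutral pH to the keto aldehyde, and the alkene, the silyl ether and the stereocentre (future C5) are not affected.

Step 6
Reactants: 6 (3R)-7-(TBDPS-oxy)-3-isopropenyl-6-oxoheptanal
Product: 8 (5S)-2-[(TBDPS-oxy)methyl]-5-isopropenylcyclopent-1-ene-1-carbaldehyde, via aldol adduct 7 (not isolated)
Conditions: piperidine (0.3 equiv), AcOH (0.3 equiv), PhMe, reflux, Dean–Stark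
Reagents that add atoms: none
Why: Amine-catalysed intramolecular aldol condensation through the aldehyde enamine attacks the activated α-silyloxy ketone, closes ring B (C1–C2 bond) as for the parent limonene keto aldehyde and does not touch C5.

Step 7
Reactants: 8 (5S)-2-[(TBDPS-oxy)methyl]-5-isopropenylcyclopent-1-ene-1-carbaldehyde
Product: 9 (2S,5R)-2-[(TBDPS-oxy)methyl]-5-isopropenylcyclopentane-1-carbaldehyde (2,5-cis; C1 epimers)
Conditions: [(Ph3P)CuH]6 (0.4 equiv), H2O (5 equiv), degassed PhMe, rt
Reagents that add atoms: none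
Why: Stryker conjugate reduction adds H to C2 and Cu to C1 on the ring face opposite to the C5 isopropenyl group, which pushes the CH2OTBDPS arm onto the isopropenyl face (sets C2, 2,5-cis) while the isolated alkene is inert and the C1 mixture is erased in step 8.

Step 8
Reactants: 9 (2S,5R)-2-[(TBDPS-oxy)methyl]-5-isopropenylcyclopentane-1-carbaldehyde; 10 methyl vinyl ketone
Product: 13 spiro enone 1-[(TBDPS-oxy)methyl]-4-isopropenylspiro[4.5]dec-6-en-8-one (C11=C7 arm cis to both ring B substituents), via piperidine enamine 11 (not isolated), via Michael adduct 12 (not isolated)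
Conditions: piperidine (1.5 equiv), TsOH (cat.), PhMe, Dean–Stark; 10 (1.5 equiv), 0 °C to reflux; then AcOH/NaOAc/H2O, reflux
Reagents that add atoms: none
Why: Stork enamine Michael addition followed by intramolecular aldol condensation (Robinson-type spiroannulation, ring A) brings methyl vinyl ketone in from the face opposite to the two cis substituents, so the C10–C9 arm is trans and the former formyl carbon C11 is cis to the isopropenyl group, which sets the quaternary centre C1.

Step 9
Reactants: 13 spiro enone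
Product: 14 TES enol ether of the spiro ketone (C7=C8 double bond in the arm cis to the isopropenyl group)
Conditions: RhCl(PPh3)3 (2 mol %), Et3SiH (1.5 equiv), PhH, 50 °C
Reagents that add atoms: triethylsilane, CC[SiH](CC)CC
Why: Rhodium-catalysed 1,4-hydrosilylation of the enone fixes the enol silane double bond at C7=C8 in the correct arm, and the hindered 1,1-disubstituted alkene reacts much more slowly.

Step 10
Reactants: 14 TES enol ether of the spiro ketone
Product: 15 tricyclic ketone 12-(TBDPS-oxy)-15-nor-2-epi-cedran-8-one (C1, C2, C5, C7 as in the target)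
Conditions: (R,R)-N,N'-bis(3,5-di-tert-butylsalicylidene)-1,2-cyclohexanediaminocobalt, C36H52CoN2O2 (5 mol %), N-fluoro-2,4,6-trimethylpyridinium triflate (1.5 equiv), PhSiH3 (1.5 equiv), 4 Å MS, PhCF3, 0 °C to rt; aq NaHCO3
Reagents that add atoms: none
Why: Proposed new method: an intramolecular Markovnikov hydroalkylation in which a simple ketone enol silane is the carbon nucleophile of a cobalt-hydride MHAT/radical–polar crossover cycle, reasoned as follows: the trivalent cobalt hydride (from the fluoride-oxidised salen complex and PhSiH3) gives H• to the open =CH2 of the isopropenyl group faster than to the trisubstituted enol silane, the tertiary C6 radical is captured by divalent cobalt and oxidised to a tetravalent alkylcobalt that acts as a tertiary cation, and C7 of the strongly π-nucleophilic enol silane, held on the same face of ring B, attacks it in a 5-exo sense to close ring C, form the quaternary–tertiary C6–C7 bond and set the only geometrically possible bridgehead C7 before Et3Si+ is lost to triflate; the closest known reaction types are the cobalt salen/N-fluoropyridinium/silane hydroalkoxylation, hydroamination and hydroarylation of unactivated alkenes and the Lewis acid (Reetz) α-tert-alkylation of enol silanes with tert-alkyl chlorides.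

Step 11
Reactants: 15 tricyclic ketone
Product: 17 C8 enol triflate (C8=C9), via potassium enolate 16 (not isolated)
Conditions: KHMDS (1.2 equiv), THF, −78 °C; PhNTf2 (1.3 equiv), −78 °C to 0 °C; aq NH4Cl
Reagents that add atoms: N-phenylbis(trifluoromethanesulfonimide), O=S(=O)(N(c1ccccc1)S(=O)(=O)C(F)(F)F)C(F)(F)F
Why: Enolate O-triflation is regiospecific because C7 is a bridgehead (Bredt) and only C9–H can be removed, and no stereocentre is α to the carbonyl on that side.

Step 12
Reactants: 17 C8 enol triflate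
Product: 18 TMSE 12-(TBDPS-oxy)-2-epi-cedr-8-en-15-oate
Conditions: Pd(OAc)2 (5 mol %), dppf (10 mol %), CO (1 atm), Me3SiCH2CH2OH (10 equiv), Et3N (3 equiv), DMF, 60 °C
Reagents that add atoms: carbon monoxide, [C-]#[O+]; 2-(trimethylsilyl)ethanol, C[Si](C)(C)CCO
Why: Palladium-catalysed alkoxycarbonylation (oxidative addition of the vinyl triflate to zerovalent palladium, CO insertion, alcoholysis) installs C15 with the C8=C9 alkene already in place.

Step 13
Reactants: 18 TMSE enoate
Product: 19 TMSE 12-(TBDPS-oxy)-10-oxo-2-epi-cedr-8-en-15-oate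
Conditions: Rh2(cap)4 (cap = caprolactamate; 1 mol %), t-BuOOH (70% aq, 8 equiv), K2CO3 (0.5 equiv), CH2Cl2, rt to 40 °C
Reagents that add atoms: tert-butyl hydroperoxide, CC(C)(C)OO
Why: Dirhodium caprolactamate/peroxide radical allylic oxidation attacks C10, the only allylic CH2 (the other allylic position C7 is a bridgehead), as it does for cyclohexene-1-carboxylates and for cedrene itself, and silyl ethers and esters tolerate it.

Step 14
Reactants: 19 enone ester
Product: 20 TMSE (10S)-10-hydroxy-12-(TBDPS-oxy)-2-epi-cedr-8-en-15-oate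
Conditions: NaBH4 (1.5 equiv), CeCl3·7H2O (1.5 equiv), MeOH/THF, −78 °C to −20 °C
Reagents that add atoms: none
Why: Luche 1,2-reduction delivers hydride to the C10 carbonyl from the exo face next to the one-carbon bridge C11, because the endo face is shielded by H5 and the endo methyl of the C5–C6 bridge, and this sets the equatorial (10S) alcohol and spares the enoate.

Step 15
Reactants: 21 9-bromononanoic acid
Product: 22 (8-carboxyoctyl)triphenylphosphonium bromide
Conditions: PPh3 (1.05 equiv), MeCN, reflux
Reagents that add atoms: triphenylphosphine, c1ccc(cc1)P(c1ccccc1)c1ccccc1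
Why: SN2 quaternisation of the phosphine by the primary bromide gives the crystalline Wittig salt.

Step 16
Reactants: 23 heptane-1,7-diol
Product: 24 7-(PMB-oxy)heptan-1-ol
Conditions: 23 (3 equiv), NaH (1 equiv), PMBCl (1 equiv), Bu4NI (cat.), THF/DMF, 0 °C to rt
Reagents that add atoms: 4-methoxybenzyl chloride, COc1ccc(CCl)cc1
Why: Williamson etherification with excess diol gives the mono-ether, and the unreacted diol is washed out with water.

Step 17
Reactants: 24 7-(PMB-oxy)heptan-1-ol
Product: 25 7-(PMB-oxy)heptanal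
Conditions: TEMPO (10 mol %), PhI(OAc)2 (1.1 equiv), CH2Cl2, rt
Reagents that add atoms: none
Why: Oxoammonium (TEMPO) oxidation stops cleanly at the aldehyde and does not touch the PMB ether.

Step 18
Reactants: 22 (8-carboxyoctyl)triphenylphosphonium bromide; 25 7-(PMB-oxy)heptanal
Product: 27 (9Z)-16-(PMB-oxy)hexadec-9-enoic acid, via phosphorus ylide 26 (not isolated)
Conditions: NaHMDS (2.1 equiv), THF, 0 °C; 25, −78 °C to rt; 1 M HCl
Reagents that add atoms: none
Why: Wittig olefination with a non-stabilised ylide under lithium-free conditions runs through the kinetically favoured cis-oxaphosphetane and sets the 9Z alkene (typically at least 95:5).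

Step 19
Reactants: 20 (10S)-allylic alcohol; 27 (9Z)-16-(PMB-oxy)hexadec-9-enoic acid
Product: 29 fully protected C10 ester, via mixed anhydride 28 (not isolated)
Conditions: 27 (1.3 equiv), 2,4,6-Cl3C6H2COCl (1.4 equiv), Et3N (2 equiv), PhMe, rt; then 20, DMAP (2 equiv), PhMe, rt to 40 °C
Reagents that add atoms: none
Why: Yamaguchi esterification acylates the hindered neopentyl-type C10 hydroxyl through the DMAP-activated acyl donor with retention, because the C10–O bond is never broken.

Step 20
Reactants: 29 fully protected C10 ester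
Product: 30 12-hydroxy 15-carboxylic acid (PMB ether retained)
Conditions: TBAF (5 equiv), THF, 0 °C to rt; aq NH4Cl
Reagents that add atoms: none
Why: Fluoride-induced desilylation cleaves the TBDPS ether and fragments the TMSE ester (β-silyl elimination to ethene) in one operation, while the PMB ether, the C10 ester and the Z alkene are inert and no epimerisable aldehyde is present yet.

Step 21
Reactants: 30 12-hydroxy 15-carboxylic acid
Product: 31 12-aldehyde 15-carboxylic acid (PMB ether retained)
Conditions: Dess–Martin periodinane (1.3 equiv), CH2Cl2, 0 °C to rt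
Reagents that add atoms: none
Why: Dess–Martin oxidation converts the only free alcohol into the C12 aldehyde under non-basic conditions, so C2 keeps its configuration and the free acid is tolerated.

Step 22
Reactants: 31 12-aldehyde 15-carboxylic acid
Product: 32 target CNP0214056.2
Conditions: DDQ (1.3 equiv), CH2Cl2/pH 7 phosphate buffer (10:1), 0 °C
Reagents that add atoms: none
Why: Oxidative PMB cleavage with DDQ (hydride abstraction to the benzylic oxocarbenium ion, then hydrolysis) runs at neutral pH, so the aldehyde α-centre, the allylic ester and the Z alkene are unaffected.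

**Compound list**
1 | (+)-limonene oxide, (4R)-1,2-epoxy-p-menth-8-ene, cis/trans mixture | CC(=C)[C@@H]1CCC2(C)OC2C1 | starting material
2 | (4R)-p-mentha-1(7),8-dien-2-ol, carbinol epimers | CC(=C)[C@@H]1CCC(=C)C(O)C1 | intermediate
3 | (6R)-6-isopropenyl-1-oxaspiro[2.5]octan-4-ol, epimer mixture | CC(=C)[C@@H]1CCC2(CO2)C(O)C1 | intermediate
4 | (4R)-1-(hydroxymethyl)-4-isopropenylcyclohexane-1,2-diol, epimer mixture | CC(=C)[C@@H]1CCC(O)(CO)C(O)C1 | intermediate
5 | (4R)-1-[(TBDPS-oxy)methyl]-4-isopropenylcyclohexane-1,2-diol | CC(=C)[C@@H]1CCC(O)(CO[Si](c2ccccc2)(c2ccccc2)C(C)(C)C)C(O)C1 | intermediate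
6 | (3R)-7-(TBDPS-oxy)-3-isopropenyl-6-oxoheptanal | CC(=C)[C@@H](CC=O)CCC(=O)CO[Si](c1ccccc1)(c1ccccc1)C(C)(C)C | intermediate
7 | aldol adduct, 2-hydroxy-2-[(TBDPS-oxy)methyl]-5-isopropenylcyclopentane-1-carbaldehyde (not isolated) | CC(=C)[C@@H]1CCC(O)(CO[Si](c2ccccc2)(c2ccccc2)C(C)(C)C)C1C=O | intermediate
8 | (5S)-2-[(TBDPS-oxy)methyl]-5-isopropenylcyclopent-1-ene-1-carbaldehyde | CC(=C)[C@@H]1CCC(CO[Si](c2ccccc2)(c2ccccc2)C(C)(C)C)=C1C=O | intermediate
9 | (2S,5R)-2-[(TBDPS-oxy)methyl]-5-isopropenylcyclopentane-1-carbaldehyde, 2,5-cis, C1 epimers | CC(=C)[C@@H]1CC[C@H](CO[Si](c2ccccc2)(c2ccccc2)C(C)(C)C)C1C=O | intermediate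
10 | methyl vinyl ketone (but-3-en-2-one) | CC(=O)C=C | starting material
11 | piperidine enamine of 9 (not isolated) | CC(=C)[C@@H]1CC[C@H](CO[Si](c2ccccc2)(c2ccccc2)C(C)(C)C)C1=CN3CCCCC3 | intermediate
12 | Michael adduct, 1-(3-oxobutyl) aldehyde with quaternary C1, formyl group cis to both ring substituents (not isolated) | CC(=C)[C@@H]1CC[C@H](CO[Si](c2ccccc2)(c2ccccc2)C(C)(C)C)[C@@]1(C=O)CCC(C)=O | intermediate
13 | spiro enone, 1-[(TBDPS-oxy)methyl]-4-isopropenylspiro[4.5]dec-6-en-8-one, CH=CH arm cis to both substituents | CC(=C)[C@@H]1CC[C@H](CO[Si](c3ccccc3)(c3ccccc3)C(C)(C)C)[C@]12C=CC(=O)CC2 | intermediate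
14 | TES enol ether, 8-(triethylsilyloxy)spiro[4.5]dec-7-ene analogue of 13 (C7=C8 in cedrane numbering) | CC(=C)[C@@H]1CC[C@H](CO[Si](c3ccccc3)(c3ccccc3)C(C)(C)C)[C@]12CC=C(O[Si](CC)(CC)CC)CC2 | intermediate
15 | tricyclic ketone, 6,6-dimethyl-2-[(TBDPS-oxy)methyl]tricyclo[5.3.1.0(1,5)]undecan-8-one, C12 arm syn to C11 | CC1(C)[C@H]2C[C@@]3(CCC2=O)[C@@H](CO[Si](c4ccccc4)(c4ccccc4)C(C)(C)C)CC[C@@H]13 | intermediate
16 | potassium C8=C9 enolate of 15 (not isolated) | CC1(C)[C@H]2C[C@@]3(CC=C2[O-])[C@@H](CO[Si](c4ccccc4)(c4ccccc4)C(C)(C)C)CC[C@@H]13.[K+] | intermediate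
17 | C8 enol triflate | CC1(C)[C@H]2C[C@@]3(CC=C2OS(=O)(=O)C(F)(F)F)[C@@H](CO[Si](c4ccccc4)(c4ccccc4)C(C)(C)C)CC[C@@H]13 | intermediate
18 | TMSE 12-(TBDPS-oxy)-2-epi-cedr-8-en-15-oate | CC1(C)[C@H]2C[C@@]3(CC=C2C(=O)OCC[Si](C)(C)C)[C@@H](CO[Si](c4ccccc4)(c4ccccc4)C(C)(C)C)CC[C@@H]13 | intermediate
19 | TMSE 12-(TBDPS-oxy)-10-oxo-2-epi-cedr-8-en-15-oate | CC1(C)[C@H]2C[C@@]3(C(=O)C=C2C(=O)OCC[Si](C)(C)C)[C@@H](CO[Si](c4ccccc4)(c4ccccc4)C(C)(C)C)CC[C@@H]13 | intermediate
20 | TMSE (10S)-10-hydroxy-12-(TBDPS-oxy)-2-epi-cedr-8-en-15-oate | CC1(C)[C@H]2C[C@@]3([C@@H](O)C=C2C(=O)OCC[Si](C)(C)C)[C@@H](CO[Si](c4ccccc4)(c4ccccc4)C(C)(C)C)CC[C@@H]13 | intermediate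
21 | 9-bromononanoic acid | OC(=O)CCCCCCCCBr | starting material
22 | (8-carboxyoctyl)triphenylphosphonium bromide | OC(=O)CCCCCCCC[P+](c1ccccc1)(c1ccccc1)c1ccccc1.[Br-] | intermediate
23 | heptane-1,7-diol | OCCCCCCCO | starting material
24 | 7-(PMB-oxy)heptan-1-ol | COc1ccc(COCCCCCCCO)cc1 | intermediate
25 | 7-(PMB-oxy)heptanal | COc1ccc(COCCCCCCC=O)cc1 | intermediate
26 | sodium 9-(triphenylphosphoranylidene)nonanoate (not isolated) | [Na+].[O-]C(=O)CCCCCCCC=P(c1ccccc1)(c1ccccc1)c1ccccc1 | intermediate
27 | (9Z)-16-(PMB-oxy)hexadec-9-enoic acid | OC(=O)CCCCCCC/C=C\CCCCCCOCc1ccc(OC)cc1 | intermediate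
28 | mixed anhydride of 27 and 2,4,6-trichlorobenzoic acid (not isolated) | O=C(CCCCCCC/C=C\CCCCCCOCc1ccc(OC)cc1)OC(=O)c1c(Cl)cc(Cl)cc1Cl | intermediate
29 | fully protected C10 ester (TMSE ester, TBDPS ether, PMB ether) | CC1(C)[C@H]2C[C@@]3([C@@H](OC(=O)CCCCCCC/C=C\CCCCCCOCc4ccc(OC)cc4)C=C2C(=O)OCC[Si](C)(C)C)[C@@H](CO[Si](c4ccccc4)(c4ccccc4)C(C)(C)C)CC[C@@H]13 | intermediate
30 | 12-hydroxy 15-carboxylic acid, PMB ether retained | CC1(C)[C@H]2C[C@@]3([C@@H](OC(=O)CCCCCCC/C=C\CCCCCCOCc4ccc(OC)cc4)C=C2C(=O)O)[C@@H](CO)CC[C@@H]13 | intermediate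
31 | 12-aldehyde 15-carboxylic acid, PMB ether retained | CC1(C)[C@H]2C[C@@]3([C@@H](OC(=O)CCCCCCC/C=C\CCCCCCOCc4ccc(OC)cc4)C=C2C(=O)O)[C@@H](C=O)CC[C@@H]13 | intermediate
32 | CNP0214056.2, (1S,2S,5S,7R,10S)-2-formyl-10-[(9Z)-16-hydroxyhexadec-9-enoyloxy]-6,6-dimethyltricyclo[5.3.1.0(1,5)]undec-8-ene-8-carboxylic acid | CC1(C)[C@H]2C[C@@]3([C@@H](OC(=O)CCCCCCC/C=C\CCCCCCO)C=C2C(=O)O)[C@@H](C=O)CC[C@@H]13 | target

**Step count:** 22 steps in total. The longest linear sequence is 18 steps (steps 1–14 and 19–22, from (+)-limonene oxide).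

**Steps most likely to fail**

Step 10 (the new reaction). The risks are hydrogen-atom transfer to the enol silane instead of the isopropenyl group, isomerisation of the alkene to the tetrasubstituted isomer, and capture of the C6 cation by the cis-disposed silyl ether oxygen. The fallback uses known chemistry and runs from 13 back to 15. Markovnikov addition of dry HCl (4 M in dioxane, CH2Cl2, −20 °C) to the isopropenyl group gives the tertiary chloride enone F1. RhCl(PPh3)3/Et3SiH 1,4-hydrosilylation then gives the chloro enol silane F2. TiCl4 (CH2Cl2, −78 °C) ionises the chloride for an intramolecular Reetz α-tert-alkylation that closes ring C and delivers ketone 15.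

Step 7. Copper hydride may be too slow on the tetrasubstituted enal or may reduce the aldehyde in a 1,2 sense. The fallback runs from 8 back to 9 and replaces hydride conjugate addition with a mask–hydrogenate–unmask sequence. mCPBA (NaHCO3, CH2Cl2, 0 °C) epoxidises only the electron-rich isopropenyl alkene to give the epoxy enal F3. Hydrogenation over Pd/C (H2, EtOAc) adds both hydrogens from the face opposite to the C5 substituent and gives the saturated epoxy aldehyde F4 with the same 2,5-cis relationship. Deoxygenation with Ph3P=Se/CF3CO2H (CH2Cl2, rt) regenerates the isopropenyl group and gives 9.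

Step 13. The electron-poor, neopentyl-type C10–H bonds may resist radical oxidation, or over-oxidation may occur elsewhere. The fallback runs from 18 back to 19 and uses ionic chemistry. γ-Deprotonation (LDA, HMPA/THF, −78 °C) to the extended enolate, followed by α-hydroxylation with 2-(phenylsulfonyl)-3-phenyloxaziridine from the exo face, gives the C8 tertiary allylic alcohol F5. Pyridinium chlorochromate (4 Å MS, CH2Cl2, rt) then effects a Babler–Dauben oxidative 1,3-transposition to the enone 19.

**Further compounds**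
F1 | step 10 | tertiary chloride enone, 4-(2-chloropropan-2-yl) analogue of 13 | CC(C)(Cl)[C@@H]1CC[C@H](CO[Si](c3ccccc3)(c3ccccc3)C(C)(C)C)[C@]12C=CC(=O)CC2
F2 | step 10 | chloro enol silane, 4-(2-chloropropan-2-yl) analogue of 14 | CC(C)(Cl)[C@@H]1CC[C@H](CO[Si](c3ccccc3)(c3ccccc3)C(C)(C)C)[C@]12CC=C(O[Si](CC)(CC)CC)CC2
F3 | step 7 | epoxy enal, 5-(2-methyloxiran-2-yl) analogue of 8 (epoxide epimers) | CC2(CO2)[C@@H]1CCC(CO[Si](c3ccccc3)(c3ccccc3)C(C)(C)C)=C1C=O
F4 | step 7 | saturated epoxy aldehyde, 5-(2-methyloxiran-2-yl) analogue of 9 (epoxide and C1 epimers) | CC2(CO2)[C@@H]1CC[C@H](CO[Si](c3ccccc3)(c3ccccc3)C(C)(C)C)C1C=O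
F5 | step 13 | C8 tertiary allylic alcohol, TMSE 8-hydroxy-12-(TBDPS-oxy)-2-epi-cedr-9-en-15-oate (exo hydroxyl) | CC1(C)[C@H]2C[C@@]3(C=C[C@@]2(O)C(=O)OCC[Si](C)(C)C)[C@@H](CO[Si](c4ccccc4)(c4ccccc4)C(C)(C)C)CC[C@@H]13
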